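**Retrosynthetic overview**
1. The C3–H bond is made last: the target comes from the bicyclic hemiketal (3-hydroxy-isoxazolidine) by hydride delivery to the convex face of its oxocarbenium ion.
2. The hemiketal comes from a keto nitrone: an intramolecular proline-mediated Mannich addition of the ketone α-carbon to the nitrone carbon closes the cyclopentane first (C3a–C6a), then the N–OH closes the isoxazolidine onto the ketone.
3. The keto nitrone is the union of 6-oxo-14-(pyridin-3-yl)tetradecanal and N-[(4Z)-13-(pyridin-3-yl)tridec-4-en-1-yl]hydroxylamine.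
4. The keto aldehyde comes from ozonolysis of a 1-alkylcyclohexene assembled from cyclohexanone (as enol triflate), 8-bromooct-1-ene and 3-bromopyridine.
5. The hydroxylamine comes from 5-chloropent-1-yne, 1,7-dibromoheptane and 3-picoline (Lindlar reduction gives the Z alkene), with N–O from N,O-bis-Boc-hydroxylamine.

Assumption: the SMILES is read as (3S,3aS,6aR) with H-3, H-3a and H-6a mutually cis and a 4Z alkene in the N-chain; labels C3, C3a, C6a follow cyclopenta[c][1,2]oxazole numbering (N1, O2).

**Route**

Step 1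
Reactants: 1 cyclohexanone
Product: 2 cyclohex-1-en-1-yl trifluoromethanesulfonate
Conditions: Tf2O (1.1 equiv), Na2CO3 (1.5 equiv), CH2Cl2, 0 °C to rt
Reagents that add atoms: trifluoromethanesulfonic anhydride O=S(=O)(OS(=O)(=O)C(F)(F)F)C(F)(F)F
Why: O-triflation of the ketone followed by loss of the α-proton gives the enol triflate (Stang enol triflate synthesis), with no stereocentre involved.

Step 2
Reactants: 3 8-bromooct-1-ene; 2 cyclohex-1-en-1-yl trifluoromethanesulfonate
Product: 5 1-(oct-7-en-1-yl)cyclohex-1-ene, via oct-7-en-1-ylmagnesium bromide 4 (not isolated)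
Conditions: Mg, THF, rt to 40 °C; then 2, Fe(acac)3 (5 mol %), THF/NMP, −30 to 0 °C
Reagents that add atoms: none
Why: Iron-catalysed Kumada-type (Kochi–Fürstner) cross-coupling joins a primary alkyl Grignard reagent to an alkenyl triflate quickly at low temperature without moving either double bond.

Step 3
Reactants: 5 1-(oct-7-en-1-yl)cyclohex-1-ene; 6 3-bromopyridine
Product: 8 3-[8-(cyclohex-1-en-1-yl)octyl]pyridine, via B-alkyl-9-BBN adduct 7 (not isolated)
Conditions: 9-BBN (1.05 equiv), THF, 0 °C to rt; then 6, PdCl2(dppf) (3 mol %), 3 M aq NaOH, THF, 65 °C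
Reagents that add atoms: none
Why: 9-BBN hydroborates only the terminal alkene (anti-Markovnikov, the trisubstituted ring alkene is untouched) and the primary alkylborane then undergoes B-alkyl Suzuki–Miyaura coupling with the bromopyridine.

Step 4
Reactants: 8 3-[8-(cyclohex-1-en-1-yl)octyl]pyridine
Product: 10 6-oxo-14-(pyridin-3-yl)tetradecanal, via secondary ozonide 9 (not isolated)
Conditions: O3, CH2Cl2, −78 °C (Sudan Red 7B end point); then PPh3, −78 °C to rt; used promptly
Reagents that add atoms: ozone [O-][O+]=O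
Why: Criegee ozonolysis of the electron-rich trisubstituted alkene is far faster than any attack on the pyridine ring, and reductive work-up unmasks the ketone and the aldehyde in one operation.

Step 5
Reactants: 11 5-chloropent-1-yne; 12 1,7-dibromoheptane
Product: 14 12-bromo-1-chlorododec-4-yne, via (5-chloropent-1-yn-1-yl)lithium 13 (not isolated)
Conditions: n-BuLi (1.0 equiv), THF, −78 °C; then 12 (3 equiv), DMPU, −78 °C to rt
Reagents that add atoms: none
Why: SN2 alkylation of the lithium acetylide occurs at a C–Br end only (C–Cl is inert under these conditions), and the excess dibromide suppresses double alkylation.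

Step 6
Reactants: 15 3-methylpyridine; 14 12-bromo-1-chlorododec-4-yne
Product: 17 3-(13-chlorotridec-9-yn-1-yl)pyridine, via (pyridin-3-ylmethyl)lithium 16 (not isolated)
Conditions: LiN(iPr)2 (1.05 equiv), THF, −78 °C; then 14, −78 to 0 °C
Reagents that add atoms: none
Why: Lateral lithiation of 3-picoline gives the picolyl anion, which displaces the primary bromide by SN2 much faster than the chloride.

Step 7
Reactants: 17 3-(13-chlorotridec-9-yn-1-yl)pyridine
Product: 18 3-[(9Z)-13-chlorotridec-9-en-1-yl]pyridine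
Conditions: H2 (1 atm), Pd/CaCO3 poisoned with Pb(OAc)2, quinoline, EtOAc, rt
Reagents that add atoms: none
Why: Lindlar semihydrogenation delivers H2 syn to the alkyne and stops at the Z alkene, leaving the primary chloride and the pyridine ring intact.

Step 8
Reactants: 18 3-[(9Z)-13-chlorotridec-9-en-1-yl]pyridine; 19 tert-butyl N-[(tert-butoxycarbonyl)oxy]carbamate
Product: 21 tert-butyl N-[(tert-butoxycarbonyl)oxy]-N-[(4Z)-13-(pyridin-3-yl)tridec-4-en-1-yl]carbamate, via 3-[(9Z)-13-iodotridec-9-en-1-yl]pyridine 20 (not isolated)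
Conditions: 19 (1.3 equiv), K2CO3, NaI (20 mol %), DMF, 50 °C
Reagents that add atoms: none
Why: Finkelstein-assisted SN2 N-alkylation of the acidic bis-Boc hydroxylamine anion can only give the mono-N-alkyl product, and the anion outcompetes the neutral pyridine nitrogen.

Step 9
Reactants: 21 tert-butyl N-[(tert-butoxycarbonyl)oxy]-N-[(4Z)-13-(pyridin-3-yl)tridec-4-en-1-yl]carbamate
Product: 22 N-[(4Z)-13-(pyridin-3-yl)tridec-4-en-1-yl]hydroxylamine
Conditions: TFA/CH2Cl2 (1:3), 0 °C; cold aq NaHCO3 work-up; used at once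
Reagents that add atoms: none
Why: Acidolysis removes both the carbamate and the carbonate Boc group as isobutene and CO2, and the free pent-4-enyl-type hydroxylamine is kept cold and used immediately to avoid Cope-type hydroamination onto the alkene.

Step 10
Reactants: 10 6-oxo-14-(pyridin-3-yl)tetradecanal; 22 N-[(4Z)-13-(pyridin-3-yl)tridec-4-en-1-yl]hydroxylamine
Product: 24 (3aS,6aR)-3-[8-(pyridin-3-yl)octyl]-1-[(4Z)-13-(pyridin-3-yl)tridec-4-en-1-yl]hexahydro-1H-cyclopenta[c][1,2]oxazol-3-ol, via keto nitrone 23 (not isolated)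
Conditions: 4 Å MS, CHCl3, 0 °C to rt, 1 h; then L-proline (30 mol %), DMSO, 0.05 M, rt, 48 h
Reagents that add atoms: none
Why: The hydroxylamine condenses with the aldehyde (much faster than with the ketone) to the Z-nitrone, and the L-proline enamine of the ketone adds to it in a 5-(enolexo)-exo-trig intramolecular Mannich reaction in which the carboxylic acid hydrogen-bonds to the nitrone oxygen and directs attack to the si face of C6a (6aR, by analogy with the proline Mannich model), while the still epimerisable C3a is drained into the cis isomer because only that isomer can close to the cis-fused hemiketal (obtained as a mixture of C3 epimers).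

Step 11
Reactants: 24 (3aS,6aR)-3-[8-(pyridin-3-yl)octyl]-1-[(4Z)-13-(pyridin-3-yl)tridec-4-en-1-yl]hexahydro-1H-cyclopenta[c][1,2]oxazol-3-ol
Product: 25 target
Conditions: Et3SiH (6 equiv), BF3·OEt2 (5 equiv), CH2Cl2, −78 to −20 °C
Reagents that add atoms: none
Why: BF3 ionises the hemiketal to the bicyclic N-alkoxy oxocarbenium ion and Et3SiH delivers hydride to its convex face, cis to H-3a and H-6a, which places the octyl chain on the concave face and sets C3 as S (Kishi-type reductive deoxygenation of a hemiketal), the Z alkene and the N–O bond being inert to ionic hydrogenation.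

**Compound list**
1 | cyclohexanone | O=C1CCCCC1 | starting material
2 | cyclohex-1-en-1-yl trifluoromethanesulfonate | O=S(=O)(OC1=CCCCC1)C(F)(F)F | intermediate
3 | 8-bromooct-1-ene | C=CCCCCCCBr | starting material
4 | oct-7-en-1-ylmagnesium bromide | C=CCCCCCC[Mg]Br | intermediate (not isolated)
5 | 1-(oct-7-en-1-yl)cyclohex-1-ene | C=CCCCCCCC1=CCCCC1 | intermediate
6 | 3-bromopyridine | Brc1cccnc1 | starting material
7 | 9-[8-(cyclohex-1-en-1-yl)octyl]-9-borabicyclo[3.3.1]nonane (B-alkyl-9-BBN adduct) | C1(CCCCCCCCB2C3CCCC2CCC3)=CCCCC1 | intermediate (not isolated)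
8 | 3-[8-(cyclohex-1-en-1-yl)octyl]pyridine | C1(CCCCCCCCc2cccnc2)=CCCCC1 | intermediate
9 | 1-[8-(pyridin-3-yl)octyl]-7,8,9-trioxabicyclo[4.2.1]nonane (secondary ozonide) | c1ccc(CCCCCCCCC23CCCCC(OO2)O3)cn1 | intermediate (not isolated)
10 | 6-oxo-14-(pyridin-3-yl)tetradecanal | O=CCCCCC(=O)CCCCCCCCc1cccnc1 | intermediate
11 | 5-chloropent-1-yne | C#CCCCCl | starting material
12 | 1,7-dibromoheptane | BrCCCCCCCBr | starting material
13 | (5-chloropent-1-yn-1-yl)lithium | [Li]C#CCCCCl | intermediate (not isolated)
14 | 12-bromo-1-chlorododec-4-yne | ClCCCC#CCCCCCCCBr | intermediate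
15 | 3-methylpyridine (3-picoline) | Cc1cccnc1 | starting material
16 | (pyridin-3-ylmethyl)lithium | [Li]Cc1cccnc1 | intermediate (not isolated)
17 | 3-(13-chlorotridec-9-yn-1-yl)pyridine | ClCCCC#CCCCCCCCCc1cccnc1 | intermediate
18 | 3-[(9Z)-13-chlorotridec-9-en-1-yl]pyridine | ClCCC/C=C\CCCCCCCCc1cccnc1 | intermediate
19 | tert-butyl N-[(tert-butoxycarbonyl)oxy]carbamate (N,O-bis-Boc-hydroxylamine) | CC(C)(C)OC(=O)NOC(=O)OC(C)(C)C | starting material
20 | 3-[(9Z)-13-iodotridec-9-en-1-yl]pyridine | ICCC/C=C\CCCCCCCCc1cccnc1 | intermediate (not isolated)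
21 | tert-butyl N-[(tert-butoxycarbonyl)oxy]-N-[(4Z)-13-(pyridin-3-yl)tridec-4-en-1-yl]carbamate | CC(C)(C)OC(=O)ON(CCC/C=C\CCCCCCCCc1cccnc1)C(=O)OC(C)(C)C | intermediate
22 | N-[(4Z)-13-(pyridin-3-yl)tridec-4-en-1-yl]hydroxylamine | ONCCC/C=C\CCCCCCCCc1cccnc1 | intermediate
23 | (1Z)-6-oxo-14-(pyridin-3-yl)-N-[(4Z)-13-(pyridin-3-yl)tridec-4-en-1-yl]tetradecan-1-imine N-oxide (keto nitrone) | O=C(CCCC/C=[N+](\[O-])CCC/C=C\CCCCCCCCc1cccnc1)CCCCCCCCc1cccnc1 | intermediate (not isolated)
24 | (3aS,6aR)-3-[8-(pyridin-3-yl)octyl]-1-[(4Z)-13-(pyridin-3-yl)tridec-4-en-1-yl]hexahydro-1H-cyclopenta[c][1,2]oxazol-3-ol, cis-fused, both C3 epimers | C(=C/CCCN1OC(O)(CCCCCCCCc2cccnc2)[C@H]2CCC[C@H]21)/CCCCCCCCc1cccnc1 | intermediate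
25 | (3S,3aS,6aR)-3-[8-(pyridin-3-yl)octyl]-1-[(4Z)-13-(pyridin-3-yl)tridec-4-en-1-yl]hexahydro-1H-cyclopenta[c][1,2]oxazole | C(=C/CCCN1O[C@@H](CCCCCCCCc2cccnc2)[C@H]2CCC[C@H]21)/CCCCCCCCc1cccnc1 | target

**Step count and risks**

Total steps: 11. Longest linear sequence: 7 (steps 5 to 11, from 5-chloropent-1-yne); the other branch is steps 1 to 4, then 10 and 11.

Steps most likely to fail:

1. Step 10 (intramolecular nitrone Mannich). An acyclic dialkyl ketone forms its proline enamine slowly, the nitrone can self-condense, and both the level and the sense of asymmetric induction are unproven for a nitrone acceptor; the adduct can also racemise by loss and re-addition of the hydroxylamine. The ee must be measured, and D-proline is the mirror-image catalyst should the sense be opposite. Fallback: set out from 10 and treat it with dilute aqueous KOH in THF at rt, where the ketone enolate attacks the aldehyde and the aldol dehydrates (intramolecular aldol condensation) to 1-(cyclopent-1-en-1-yl)-9-(pyridin-3-yl)nonan-1-one F1. Conjugate addition of 22 to F1 (EtOH, rt) with spontaneous hemiketalisation then gives 24 as the racemate, that is together with the (3aR,6aS)-enantiomer of the hemiketal F2. The conditions of step 11 convert this pair into 25 and the (3R,3aR,6aS)-enantiomer of the target F3, which is removed by preparative HPLC on a cellulose tris(3,5-dimethylphenylcarbamate) phase, so the fallback rejoins the route at 25.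

2. Step 11 (hemiketal reduction). Lewis-acid binding at the isoxazolidine nitrogen can disfavour ionisation, the hemiketal can sit as the open keto hydroxylamine, and facial selectivity at C3 is inferred from the bicyclic shape only. Fallback: set out from 24 and reduce the open keto form under reagent control with (S)-2-methyl-CBS-oxazaborolidine (20 mol %) and BH3·SMe2 in THF at −20 °C (ethanolamine work-up to free the pyridines from borane) to (1R)-1-[(1S,2R)-2-{hydroxy[(4Z)-13-(pyridin-3-yl)tridec-4-en-1-yl]amino}cyclopentyl]-9-(pyridin-3-yl)nonan-1-ol F4. Mitsunobu cyclodehydration of F4 with PBu3 and 1,1'-(azodicarbonyl)dipiperidine (ADDP) in toluene lets the N–OH oxygen displace the activated carbinol with inversion, giving the 3S centre and rejoining the route at 25.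

3. Step 6 (3-picoline alkylation). Metalation of 3-picoline is incomplete, and the strongly basic picolyl anion can cause elimination or propargylic deprotonation of 14. Fallback: set out from 11 and, via 13, alkylate with 3 (THF/DMPU, −78 °C to rt) to give 13-chlorotridec-1-en-9-yne F5. Hydroborate the terminal alkene of F5 selectively with 9-BBN to 9-(13-chlorotridec-9-yn-1-yl)-9-borabicyclo[3.3.1]nonane F6, and couple this in the same flask with 6 (PdCl2(dppf), 3 M aq NaOH, THF, 65 °C; B-alkyl Suzuki–Miyaura), rejoining the route at 17.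

**Further compounds**
F1 | step 10 | 1-(cyclopent-1-en-1-yl)-9-(pyridin-3-yl)nonan-1-one | O=C(CCCCCCCCc1cccnc1)C1=CCCC1
F2 | step 10 | (3aR,6aS)-3-[8-(pyridin-3-yl)octyl]-1-[(4Z)-13-(pyridin-3-yl)tridec-4-en-1-yl]hexahydro-1H-cyclopenta[c][1,2]oxazol-3-ol (enantiomer of 24) | C(=C/CCCN1OC(O)(CCCCCCCCc2cccnc2)[C@@H]2CCC[C@@H]21)/CCCCCCCCc1cccnc1
F3 | step 10 | (3R,3aR,6aS)-3-[8-(pyridin-3-yl)octyl]-1-[(4Z)-13-(pyridin-3-yl)tridec-4-en-1-yl]hexahydro-1H-cyclopenta[c][1,2]oxazole (enantiomer of 25) | C(=C/CCCN1O[C@H](CCCCCCCCc2cccnc2)[C@@H]2CCC[C@@H]21)/CCCCCCCCc1cccnc1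
F4 | step 11 | (1R)-1-[(1S,2R)-2-{hydroxy[(4Z)-13-(pyridin-3-yl)tridec-4-en-1-yl]amino}cyclopentyl]-9-(pyridin-3-yl)nonan-1-ol | ON(CCC/C=C\CCCCCCCCc1cccnc1)[C@@H]1CCC[C@@H]1[C@H](O)CCCCCCCCc1cccnc1
F5 | step 6 | 13-chlorotridec-1-en-9-yne | C=CCCCCCCC#CCCCCl
F6 | step 6 | 9-(13-chlorotridec-9-yn-1-yl)-9-borabicyclo[3.3.1]nonane | ClCCCC#CCCCCCCCCB1C2CCCC1CCC2
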